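**Retrosynthetic overview**
- Target: (2S)-6-(2,3-dihydroxybenzyl)-5,7-dihydroxyflavanone. Ring C (O1–C2–C3–C4–C4a–C8a) is closed last by a catalyst-controlled 6-endo oxa-Michael addition of O1 to C2 of a benzylidene β-ketoester. The tert-butyl ester on C3 is a traceless activating group lost as CO2 in the same flask, and the E/Z isomers converge on 2S.
- Enabling feature: C3 lies between the C4 carbonyl and the acceptor carbon C2, so it can carry the ester. On ring A the O1-bearing C8a is para to the benzyl-bearing C6, so the A/D unit is a symmetric 4-benzyl-3,5-bis(benzyloxy)phenol with two equivalent ortho carbons. Acylation gives one ketone in which O1 is the only free hydroxyl beside C4=O (O5, O7 benzylated), which fixes 6- over 8-benzyl.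
- Disconnections: O1–C2 and C2=C3 (benzaldehyde, Knoevenagel); C3–CO2tBu (Boc2O); C4–C4a (Friedel–Crafts acetylation); C6–CH2 (ortho-lithiation between the two OBn groups of silylated 3,5-bis(benzyloxy)phenol, addition to 2,3-bis(benzyloxy)benzaldehyde, ionic deoxygenation).
- Ring order: rings A, B and D are purchased arenes; ring C is the only ring made and is formed in step 7; hydrogenolysis of four benzyl ethers ends the route.

Key step: step 7

Remark: the quinidine-derived pseudoenantiomer of the cinchona thiourea is assumed to deliver the 2S series; should the sense be opposite, the quinine-derived catalyst is used and nothing else changes.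

**Step 1**
Reactants: 1 3,5-bis(benzyloxy)phenol
Product: 2 [3,5-bis(benzyloxy)phenoxy]tri(propan-2-yl)silane
Conditions: TIPSCl, imidazole, DMF, rt
Reagents that add atoms: triisopropylsilyl chloride, CC(C)[Si](Cl)(C(C)C)C(C)C
Why: Imidazole-promoted silylation of the only free phenol caps O1 with a bulky, weakly coordinating group, so that the lithiation in step 2 is steered to the carbon between the two benzyloxy groups.

**Step 2**
Reactants: 2 [3,5-bis(benzyloxy)phenoxy]tri(propan-2-yl)silane; 3 2,3-bis(benzyloxy)benzaldehyde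
Product: 5 [2,6-bis(benzyloxy)-4-(triisopropylsilyloxy)phenyl][2,3-bis(benzyloxy)phenyl]methanol (racemic), via aryllithium 4 (not isolated)
Conditions: n-BuLi, THF, 0 °C; then 3, −78 °C to rt; H2O quench
Reagents that add atoms: none
Why: Directed ortho-metalation: the ring C–H flanked by the two benzyloxy groups is the most acidic and best coordinated site (the bulky OTIPS shields its own ortho positions), and 1,2-addition of the aryllithium to the aldehyde should give the diarylcarbinol, whose racemic carbinol centre is removed in step 3.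

**Step 3**
Reactants: 5 [2,6-bis(benzyloxy)-4-(triisopropylsilyloxy)phenyl][2,3-bis(benzyloxy)phenyl]methanol
Product: 7 3,5-bis(benzyloxy)-4-[2,3-bis(benzyloxy)benzyl]phenol, via silyl ether diarylmethane 6 (not isolated)
Conditions: Et3SiH, TFA, CH2Cl2, −20 to 0 °C; evaporate; then TBAF, THF, 0 °C
Reagents that add atoms: none
Why: Ionic hydrogenation: TFA ionises the doubly benzylic alcohol to a cation stabilised by the 2,4,6-trioxygenated ring, Et3SiH delivers hydride, and fluoride then cleaves the aryl silyl ether to free O1.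

**Step 4**
Reactants: 7 3,5-bis(benzyloxy)-4-[2,3-bis(benzyloxy)benzyl]phenol
Product: 8 1-{2,4-bis(benzyloxy)-3-[2,3-bis(benzyloxy)benzyl]-6-hydroxyphenyl}ethan-1-one
Conditions: Ac2O, BF3·OEt2, CH2Cl2, 0 °C to rt; aq. NaOAc work-up
Reagents that add atoms: acetic anhydride, CC(=O)OC(C)=O
Why: Friedel–Crafts acylation (O-acetate/Fries manifold) of a phloroglucinol-type phenol: the para position is blocked by the benzyl group and the two ortho positions are equivalent by symmetry, so a single ortho-hydroxy ketone should form, with O1 free and hydrogen-bonded to the carbonyl and O5 still benzylated.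

**Step 5**
Reactants: 8 1-{2,4-bis(benzyloxy)-3-[2,3-bis(benzyloxy)benzyl]-6-hydroxyphenyl}ethan-1-one
Product: 9 tert-butyl 3-{2,4-bis(benzyloxy)-3-[2,3-bis(benzyloxy)benzyl]-6-hydroxyphenyl}-3-oxopropanoate
Conditions: LiHMDS (3.3 equiv), THF, −78 °C; Boc2O (1.1 equiv), −78 to 0 °C; 1 M HCl quench
Reagents that add atoms: di-tert-butyl dicarbonate, CC(C)(C)OC(=O)OC(=O)OC(C)(C)C
Why: Claisen-type C-acylation of the ketone enolate (phenoxide–enolate dianion) with Boc2O, any O-Boc phenoxide being able to pass its acyl group to the enolate carbon in Baker–Venkataraman fashion; the third equivalent of base stores the product as its enolate and the tert-butyl ester resists lactonisation to a 4-hydroxycoumarin.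

**Step 6**
Reactants: 9 tert-butyl 3-{2,4-bis(benzyloxy)-3-[2,3-bis(benzyloxy)benzyl]-6-hydroxyphenyl}-3-oxopropanoate; 10 benzaldehyde
Product: 11 tert-butyl 2-{2,4-bis(benzyloxy)-3-[2,3-bis(benzyloxy)benzyl]-6-hydroxybenzoyl}-3-phenylprop-2-enoate (E/Z mixture)
Conditions: piperidine (0.2 equiv), AcOH (0.2 equiv), 4 Å MS, toluene, rt
Reagents that add atoms: none
Why: Knoevenagel condensation under piperidinium acetate (iminium activation of the aldehyde, water removed by sieves), which should give the benzylidene as an E/Z mixture that is used as such because step 7 is stereoconvergent.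

**Step 7**
Reactants: 11 tert-butyl 2-{2,4-bis(benzyloxy)-3-[2,3-bis(benzyloxy)benzyl]-6-hydroxybenzoyl}-3-phenylprop-2-enoate (E/Z mixture)
Product: 13 (2S)-5,7-bis(benzyloxy)-6-[2,3-bis(benzyloxy)benzyl]-2-phenylchroman-4-one, via flavanone-3-carboxylate 12 (not isolated)
Conditions: quinidine-derived 3,5-bis(trifluoromethyl)phenyl thiourea (10 mol%), toluene, −25 °C; then TsOH·H2O (0.5 equiv), 80 °C
Reagents that add atoms: none
Why: The bifunctional cinchona thiourea binds the 1,3-dicarbonyl of 11 through its two N–H bonds while its quinuclidine nitrogen takes up the O1–H proton, so the phenoxide adds to C2 of the doubly activated benzylidene in an enantioselective intramolecular oxa-Michael addition; the closest known reaction type is the thiourea-catalysed cyclisation of 2-hydroxyaryl alkylidene β-ketoesters to flavanone-3-carboxylates. Ring C (O1–C2–C3–C4–C4a–C8a) closes in the 6-endo-trig mode. The new stereocentre C2 is set by the catalyst alone, since the substrate has no other stereo-element, and because conjugate addition is reversible under the basic catalyst the E and Z isomers of 11 interconvert through the adduct and are funnelled into the same 2S series. Acid then cleaves the tert-butyl ester with loss of 2-methylpropene and the β-keto acid decarboxylates, which erases C3 (both epimers and the enol of 12 converge on 13) without touching C2, since 13 has no free 5-OH and no base is present to trigger retro-oxa-Michael. The step needs regioselectivity between O1 and O5 and enantioselectivity: the first is secured because O5 is benzylated and O1 is the only free hydroxyl beside the C4 carbonyl, the second by the tert-butyl ester, which makes the acceptor reactive at −25 °C where the uncatalysed background should be slow.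

**Step 8**
Reactants: 13 (2S)-5,7-bis(benzyloxy)-6-[2,3-bis(benzyloxy)benzyl]-2-phenylchroman-4-one
Product: 14 (2S)-6-(2,3-dihydroxybenzyl)-5,7-dihydroxy-2-phenylchroman-4-one
Conditions: H2 (1 atm), 10% Pd/C, EtOAc–MeOH, rt
Reagents that add atoms: none
Why: Hydrogenolysis of four aryl benzyl ethers over Pd/C in neutral medium, which leaves the diarylmethane, the aryl ketone and C2 untouched and avoids the base-induced retro-oxa-Michael that would racemise C2 and scramble the 6-/8-benzyl isomers.

**Compound list**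
1 | 3,5-bis(benzyloxy)phenol | Oc1cc(OCc2ccccc2)cc(OCc2ccccc2)c1 | starting material
2 | [3,5-bis(benzyloxy)phenoxy]tri(propan-2-yl)silane | CC(C)[Si](Oc1cc(OCc2ccccc2)cc(OCc2ccccc2)c1)(C(C)C)C(C)C | intermediate
3 | 2,3-bis(benzyloxy)benzaldehyde | O=Cc1cccc(OCc2ccccc2)c1OCc1ccccc1 | starting material
4 | [2,6-bis(benzyloxy)-4-(triisopropylsilyloxy)phenyl]lithium | [Li]c1c(OCc2ccccc2)cc(O[Si](C(C)C)(C(C)C)C(C)C)cc1OCc1ccccc1 | intermediate
5 | [2,6-bis(benzyloxy)-4-(triisopropylsilyloxy)phenyl][2,3-bis(benzyloxy)phenyl]methanol (racemic) | OC(c1cccc(OCc2ccccc2)c1OCc1ccccc1)c1c(OCc2ccccc2)cc(O[Si](C(C)C)(C(C)C)C(C)C)cc1OCc1ccccc1 | intermediate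
6 | {3,5-bis(benzyloxy)-4-[2,3-bis(benzyloxy)benzyl]phenoxy}tri(propan-2-yl)silane | CC(C)[Si](Oc1cc(OCc2ccccc2)c(Cc2cccc(OCc3ccccc3)c2OCc2ccccc2)c(OCc2ccccc2)c1)(C(C)C)C(C)C | intermediate
7 | 3,5-bis(benzyloxy)-4-[2,3-bis(benzyloxy)benzyl]phenol | Oc1cc(OCc2ccccc2)c(Cc2cccc(OCc3ccccc3)c2OCc2ccccc2)c(OCc2ccccc2)c1 | intermediate
8 | 1-{2,4-bis(benzyloxy)-3-[2,3-bis(benzyloxy)benzyl]-6-hydroxyphenyl}ethan-1-one | CC(=O)c1c(O)cc(OCc2ccccc2)c(Cc2cccc(OCc3ccccc3)c2OCc2ccccc2)c1OCc1ccccc1 | intermediate
9 | tert-butyl 3-{2,4-bis(benzyloxy)-3-[2,3-bis(benzyloxy)benzyl]-6-hydroxyphenyl}-3-oxopropanoate | CC(C)(C)OC(=O)CC(=O)c1c(O)cc(OCc2ccccc2)c(Cc2cccc(OCc3ccccc3)c2OCc2ccccc2)c1OCc1ccccc1 | intermediate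
10 | benzaldehyde | O=Cc1ccccc1 | starting material
11 | tert-butyl 2-{2,4-bis(benzyloxy)-3-[2,3-bis(benzyloxy)benzyl]-6-hydroxybenzoyl}-3-phenylprop-2-enoate (E/Z mixture) | CC(C)(C)OC(=O)C(=Cc1ccccc1)C(=O)c1c(O)cc(OCc2ccccc2)c(Cc2cccc(OCc3ccccc3)c2OCc2ccccc2)c1OCc1ccccc1 | intermediate
12 | tert-butyl (2S)-5,7-bis(benzyloxy)-6-[2,3-bis(benzyloxy)benzyl]-4-oxo-2-phenylchromane-3-carboxylate (C3 epimers and enol) | CC(C)(C)OC(=O)C1C(=O)c2c(OCc3ccccc3)c(Cc3cccc(OCc4ccccc4)c3OCc3ccccc3)c(OCc3ccccc3)cc2O[C@@H]1c1ccccc1 | intermediate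
13 | (2S)-5,7-bis(benzyloxy)-6-[2,3-bis(benzyloxy)benzyl]-2-phenylchroman-4-one | O=C1C[C@@H](c2ccccc2)Oc2cc(OCc3ccccc3)c(Cc3cccc(OCc4ccccc4)c3OCc3ccccc3)c(OCc3ccccc3)c21 | intermediate
14 | (2S)-6-(2,3-dihydroxybenzyl)-5,7-dihydroxy-2-phenylchroman-4-one | O=C1C[C@@H](c2ccccc2)Oc2cc(O)c(Cc3cccc(O)c3O)c(O)c21 | target

**Step count and risks**
Total steps: 8. Longest linear sequence: 8 steps (1 to 14); 3 and 10 are purchased and enter at steps 2 and 6.

Steps most likely to fail:

1. Step 7. The di-ortho-substituted aroyl group twists the acceptor out of conjugation, so turnover in the chiral pocket may be slow and uncatalysed or premature cyclisation may erode the enantiomeric purity. The hot acid stage may also start to cleave the benzyl ether beside the carbonyl. The fallback sets out from 8 and returns at 13, with C2 set on a preformed ring C. Condensation of 8 with DMF dimethyl acetal (toluene, 90 °C) should give the enaminone (E)-1-{2,4-bis(benzyloxy)-3-[2,3-bis(benzyloxy)benzyl]-6-hydroxyphenyl}-3-(dimethylamino)prop-2-en-1-one F1. Acid (HCl, CH2Cl2) should close it through the only free ortho hydroxyl to the chromone 5,7-bis(benzyloxy)-6-[2,3-bis(benzyloxy)benzyl]-4H-chromen-4-one F2. A Pd(II)/t-BuPyOx- or Rh/chiral-diene-catalysed asymmetric conjugate addition of phenylboronic acid, with the ligand antipode chosen for 2S, should then give 13.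

2. Step 2. Deprotonation at the benzylic OCH2Ph positions (followed by [1,2]-Wittig rearrangement) or lithiation beside OTIPS may compete with metalation between the two benzyloxy groups. The fallback sets out from 1 and returns at 5, with the polarity of the coupling inverted. Vilsmeier–Haack formylation of 1 (POCl3, DMF) para to the hydroxyl should give 2,6-bis(benzyloxy)-4-hydroxybenzaldehyde F3, separable from the ortho isomer. Silylation (TIPSCl, imidazole) should give 2,6-bis(benzyloxy)-4-(triisopropylsilyloxy)benzaldehyde F4. Addition of [2,3-bis(benzyloxy)phenyl]lithium F5, made by bromine–lithium exchange from purchased 1,2-bis(benzyloxy)-3-bromobenzene at −78 °C, should give 5.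

3. Step 4. The Lewis acid may cleave the benzyl ether ortho to the new carbonyl by chelation, stop at O-acetylation, or fragment the electron-rich diarylmethane. The fallback sets out from 7 and returns at 8, and needs no acid. Magnesium-mediated ortho-formylation (MgCl2, Et3N, paraformaldehyde, MeCN, reflux) should give 2,4-bis(benzyloxy)-3-[2,3-bis(benzyloxy)benzyl]-6-hydroxybenzaldehyde F6. Addition of MeMgBr should give 1-{2,4-bis(benzyloxy)-3-[2,3-bis(benzyloxy)benzyl]-6-hydroxyphenyl}ethan-1-ol F7. Oxidation of the benzylic alcohol with MnO2 should give 8.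

**Further compounds**
F1 | step 7 | (E)-1-{2,4-bis(benzyloxy)-3-[2,3-bis(benzyloxy)benzyl]-6-hydroxyphenyl}-3-(dimethylamino)prop-2-en-1-one | CN(C)/C=C/C(=O)c1c(O)cc(OCc2ccccc2)c(Cc2cccc(OCc3ccccc3)c2OCc2ccccc2)c1OCc1ccccc1
F2 | step 7 | 5,7-bis(benzyloxy)-6-[2,3-bis(benzyloxy)benzyl]-4H-chromen-4-one | O=c1ccoc2cc(OCc3ccccc3)c(Cc3cccc(OCc4ccccc4)c3OCc3ccccc3)c(OCc3ccccc3)c12
F3 | step 2 | 2,6-bis(benzyloxy)-4-hydroxybenzaldehyde | O=Cc1c(OCc2ccccc2)cc(O)cc1OCc1ccccc1
F4 | step 2 | 2,6-bis(benzyloxy)-4-(triisopropylsilyloxy)benzaldehyde | O=Cc1c(OCc2ccccc2)cc(O[Si](C(C)C)(C(C)C)C(C)C)cc1OCc1ccccc1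
F5 | step 2 | [2,3-bis(benzyloxy)phenyl]lithium | [Li]c1cccc(OCc2ccccc2)c1OCc1ccccc1
F6 | step 4 | 2,4-bis(benzyloxy)-3-[2,3-bis(benzyloxy)benzyl]-6-hydroxybenzaldehyde | O=Cc1c(O)cc(OCc2ccccc2)c(Cc2cccc(OCc3ccccc3)c2OCc2ccccc2)c1OCc1ccccc1
F7 | step 4 | 1-{2,4-bis(benzyloxy)-3-[2,3-bis(benzyloxy)benzyl]-6-hydroxyphenyl}ethan-1-ol (racemic) | CC(O)c1c(O)cc(OCc2ccccc2)c(Cc2cccc(OCc3ccccc3)c2OCc2ccccc2)c1OCc1ccccc1
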